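## Retrosynthetic overview

1. Feature: the prenylated carbons C6 (ring A) and C3' (ring B) each lie ortho to an oxygen (on C5, on C2') whose second ortho carbon (C4a, C1') is a fully substituted skeletal carbon. Both aryl–CH2 bonds are therefore cut back to O-(1,1-dimethylallyl) ethers and made together by a double aromatic Claisen rearrangement.
2. The hydroxyquinone (ring B) is traced to a 2',4',5'-trimethoxyarene: Ce(IV) oxidative demethylation across C2'/C5', then OMe to OH exchange at C4'.
3. Rings A and B are bought. Ring C is the only ring formed, by O1–C2 Mitsunobu closure of a (2R)-2,3-diarylpropan-1-ol before any alkene is present.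
4. C3 is set together with the C3–C4 bond by Evans alkylation of the ring-B arylacetyl imide with a locally symmetric ring-A benzyl bromide. The two ortho oxygens are carried as tosylates and O2' as a benzyl ether, so the three phenols are released in two separate stages.

Key step: step 18

Remark on the chemistry: isoflavan numbering is used. The stereodescriptor of the target SMILES reads as (3R) (C2 > C1' > C4 > H), and the same spatial arrangement is (R) in every chiral intermediate from 15 onward. Enol ether 8 is carried as an E/Z mixture because both isomers give the same aldehyde.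

## Route

Step 1
Reactants: 1 2,4,6-trihydroxybenzaldehyde
Product: 2 2,6-dihydroxy-4-methoxybenzaldehyde
Conditions: Me2SO4 (1.0 equiv), K2CO3 (1.0 equiv), acetone, rt to 40 °C
Reagents that add atoms: dimethyl sulfate COS(=O)(=O)OC
Why: Williamson-type O-methylation with one equivalent of base should pick the 4-OH, which is the most acidic hydroxyl (para to the formyl group) and the only one not hydrogen-bonded to the carbonyl oxygen, while the hard electrophile limits C-methylation.

Step 2
Reactants: 2 2,6-dihydroxy-4-methoxybenzaldehyde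
Product: 3 2-formyl-5-methoxybenzene-1,3-diyl bis(4-methylbenzenesulfonate)
Conditions: TsCl (2.4 equiv), Et3N, DMAP (cat.), CH2Cl2, 0 °C to rt
Reagents that add atoms: 4-toluenesulfonyl chloride Cc1ccc(cc1)S(=O)(=O)Cl
Why: Sulfonylation of both phenols gives electron-withdrawing groups that should keep the later benzylic bromide from ionising as a 2,4,6-trialkoxybenzyl halide would, and they are orthogonal to the benzyl ether planned for ring B.

Step 3
Reactants: 3 2-formyl-5-methoxybenzene-1,3-diyl bis(4-methylbenzenesulfonate)
Product: 4 2-(hydroxymethyl)-5-methoxybenzene-1,3-diyl bis(4-methylbenzenesulfonate)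
Conditions: NaBH4, THF/MeOH, 0 °C
Reagents that add atoms: none
Why: Borohydride reduction of an aryl aldehyde, to which aryl sulfonates are inert.

Step 4
Reactants: 4 2-(hydroxymethyl)-5-methoxybenzene-1,3-diyl bis(4-methylbenzenesulfonate)
Product: 5 2-(bromomethyl)-5-methoxybenzene-1,3-diyl bis(4-methylbenzenesulfonate)
Conditions: PBr3 (0.4 equiv), CH2Cl2, 0 °C
Reagents that add atoms: phosphorus tribromide BrP(Br)Br
Why: Alcohol-to-bromide exchange through the phosphite ester (SN2 by bromide) meets no acid-labile group, and the product is a deactivated para-methoxybenzyl-type bromide that should be storable.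

Step 5
Reactants: 6 2-hydroxy-4,5-dimethoxybenzaldehyde
Product: 7 2-(benzyloxy)-4,5-dimethoxybenzaldehyde
Conditions: BnBr, K2CO3, DMF, 50 °C
Reagents that add atoms: benzyl bromide BrCc1ccccc1
Why: Williamson etherification masks the future O2' with a group that survives base, hydride and Mitsunobu conditions and is removed by hydrogenolysis while the molecule is still free of alkenes.

Step 6
Reactants: 7 2-(benzyloxy)-4,5-dimethoxybenzaldehyde
Product: 8 1-(benzyloxy)-4,5-dimethoxy-2-(2-methoxyethenyl)benzene (E/Z mixture)
Conditions: MeOCH2PPh3Cl, KOt-Bu, THF, 0 °C to rt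
Reagents that add atoms: (methoxymethyl)triphenylphosphonium chloride COC[P+](c1ccccc1)(c1ccccc1)c1ccccc1.[Cl-]
Why: Wittig methoxymethylenation of a non-enolisable aryl aldehyde is the standard one-carbon homologation.

Step 7
Reactants: 8 1-(benzyloxy)-4,5-dimethoxy-2-(2-methoxyethenyl)benzene
Product: 9 2-[2-(benzyloxy)-4,5-dimethoxyphenyl]acetaldehyde
Conditions: 2 M aq HCl, THF, 45 °C
Reagents that add atoms: water O
Why: Acid hydrolysis of the enol ether (C-protonation, hydration of the oxocarbenium ion, loss of methanol) leaves the aryl benzyl and methyl ethers untouched.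

Step 8
Reactants: 9 2-[2-(benzyloxy)-4,5-dimethoxyphenyl]acetaldehyde
Product: 10 2-[2-(benzyloxy)-4,5-dimethoxyphenyl]acetic acid
Conditions: NaClO2, NaH2PO4, 2-methylbut-2-ene (excess), t-BuOH/H2O, 0 °C to rt
Reagents that add atoms: sodium chlorite [Na+].[O-]Cl=O
Why: Pinnick oxidation converts the sensitive arylacetaldehyde to the acid under buffered conditions, and the alkene scavenger removes hypochlorous acid before it can chlorinate the electron-rich ring.

Step 9
Reactants: 10 2-[2-(benzyloxy)-4,5-dimethoxyphenyl]acetic acid; 11 (R)-4-benzyl-1,3-oxazolidin-2-one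
Product: 13 (4R)-4-benzyl-3-{2-[2-(benzyloxy)-4,5-dimethoxyphenyl]acetyl}-1,3-oxazolidin-2-one, via mixed pivalic anhydride 12 (not isolated)
Conditions: PivCl, Et3N, THF, −20 °C; then LiCl, 11, −20 °C to rt
Reagents that add atoms: pivaloyl chloride CC(C)(C)C(=O)Cl (its atoms are carried in 12 only)
Why: N-acylation of the Evans oxazolidinone through the mixed anhydride, in which the nucleophile attacks the unhindered arylacetyl carbonyl rather than the pivaloyl carbonyl.

Step 10
Reactants: 13 (4R)-4-benzyl-3-{2-[2-(benzyloxy)-4,5-dimethoxyphenyl]acetyl}-1,3-oxazolidin-2-one; 5 2-(bromomethyl)-5-methoxybenzene-1,3-diyl bis(4-methylbenzenesulfonate)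
Product: 15 (4R)-4-benzyl-3-{(2R)-2-[2-(benzyloxy)-4,5-dimethoxyphenyl]-3-[4-methoxy-2,6-bis(tosyloxy)phenyl]propanoyl}-1,3-oxazolidin-2-one, via sodium (Z)-enolate 14 (not isolated)
Conditions: NaHMDS (1.05 equiv), THF, −78 °C; then 5, −78 to −20 °C
Reagents that add atoms: sodium hexamethyldisilazide C[Si](C)(C)[N-][Si](C)(C)C.[Na+] (sodium is carried in 14 only)
Why: In this Evans asymmetric alkylation the chelated (Z)-enolate is shielded on one face by the C4 benzyl group of the (R)-auxiliary, so the bromide should enter from the open face and set the future C3 as (R) (priorities C=O > aryl > CH2Ar), while allylic strain in the product disfavours re-enolisation.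

Step 11
Reactants: 15 (4R)-4-benzyl-3-{(2R)-2-[2-(benzyloxy)-4,5-dimethoxyphenyl]-3-[4-methoxy-2,6-bis(tosyloxy)phenyl]propanoyl}-1,3-oxazolidin-2-one
Product: 16 (2R)-2-[2-(benzyloxy)-4,5-dimethoxyphenyl]-3-[4-methoxy-2,6-bis(tosyloxy)phenyl]propan-1-ol
Conditions: LiBH4, H2O (1 equiv), Et2O/THF, 0 °C
Reagents that add atoms: none
Why: Reductive cleavage of the N-acyl oxazolidinone at the exocyclic carbonyl releases the auxiliary, and the transient aldehyde is reduced faster than it can enolise, so the centre should be kept and the sulfonates and benzyl ether are inert.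

Step 12
Reactants: 16 (2R)-2-[2-(benzyloxy)-4,5-dimethoxyphenyl]-3-[4-methoxy-2,6-bis(tosyloxy)phenyl]propan-1-ol
Product: 17 2-{(2R)-2-[2-(benzyloxy)-4,5-dimethoxyphenyl]-3-hydroxypropyl}-5-methoxybenzene-1,3-diol
Conditions: KOH (excess), dioxane/H2O, 90 °C, Ar; then 1 M HCl
Reagents that add atoms: none
Why: Alkaline hydrolysis of aryl sulfonates by hydroxide attack at sulfur frees only the two ring-A phenols, the alcohol-free medium prevents formation of an alkyl tosylate that could re-alkylate the phenoxides, and the stereocentre is no longer next to a carbonyl group.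

Step 13
Reactants: 17 2-{(2R)-2-[2-(benzyloxy)-4,5-dimethoxyphenyl]-3-hydroxypropyl}-5-methoxybenzene-1,3-diol
Product: 18 (3R)-2'-benzyloxy-5-hydroxy-7,4',5'-trimethoxyisoflavan
Conditions: PPh3, DIAD, THF (0.01 M), 0 °C to rt
Reagents that add atoms: none
Why: Intramolecular Mitsunobu etherification (6-exo-tet) closes ring C at the achiral CH2 carbon; the two ring-A phenols are interchanged by rotation about C4–C4a and give the same chroman with the other one left as 5-OH, and the benzyl ether on O2' excludes the faster five-ring closure to a dihydrobenzofuran.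

Step 14
Reactants: 18 (3R)-2'-benzyloxy-5-hydroxy-7,4',5'-trimethoxyisoflavan
Product: 19 (3R)-5,2'-dihydroxy-7,4',5'-trimethoxyisoflavan
Conditions: H2 (1 atm), 10% Pd/C, EtOAc/MeOH, rt
Reagents that add atoms: none
Why: Hydrogenolysis of the benzyl aryl ether is safe because no alkene is present and the O1–C2 bond of ring C is not benzylic.

Step 15
Reactants: 20 2-methylbut-3-yn-2-ol
Product: 22 methyl 2-methylbut-3-yn-2-yl carbonate, via lithium alkoxide 21 (not isolated)
Conditions: n-BuLi (1.0 equiv), THF, −78 °C; then ClCO2Me, −78 °C to rt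
Reagents that add atoms: methyl chloroformate COC(=O)Cl; n-butyllithium [Li]CCCC (lithium is carried in 21 only)
Why: One equivalent of base removes the hydroxyl proton in preference to the alkyne proton, and O-acylation of the tertiary alkoxide gives the propargylic carbonate.

Step 16
Reactants: 19 (3R)-5,2'-dihydroxy-7,4',5'-trimethoxyisoflavan; 22 methyl 2-methylbut-3-yn-2-yl carbonate
Product: 23 (3R)-5,2'-bis(1,1-dimethylprop-2-ynyloxy)-7,4',5'-trimethoxyisoflavan
Conditions: 22 (3 equiv), CuCl2·2H2O (5 mol %), DBU, MeCN, 0 °C to rt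
Reagents that add atoms: none
Why: In this copper-catalysed propargylic substitution a copper allenylidene-type electrophile is captured by phenoxide at the tertiary carbon, which is the established way to make hindered aryl 1,1-dimethylpropargyl ethers that SN2 chemistry cannot reach, at a temperature far below chromene formation.

Step 17
Reactants: 23 (3R)-5,2'-bis(1,1-dimethylprop-2-ynyloxy)-7,4',5'-trimethoxyisoflavan
Product: 24 (3R)-5,2'-bis(1,1-dimethylallyloxy)-7,4',5'-trimethoxyisoflavan
Conditions: H2 (1 atm), Lindlar catalyst, quinoline, EtOAc, rt, stopped after 2 equiv H2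
Reagents that add atoms: none
Why: Lindlar semi-hydrogenation takes both terminal alkynes to vinyl groups, and the poisoned catalyst should hold back over-reduction and C–O hydrogenolysis.

Step 18
Reactants: 24 (3R)-5,2'-bis(1,1-dimethylallyloxy)-7,4',5'-trimethoxyisoflavan
Product: 27 (3R)-5,2'-dihydroxy-7,4',5'-trimethoxy-6,3'-diprenylisoflavan, via 6-prenyl 2'-monoether 25 (not isolated), via 3'-prenyl 5-monoether 26 (not isolated)
Conditions: PhNEt2 (degassed), 135 °C, Ar, sealed tube
Reagents that add atoms: none
Why: Each tertiary allyl aryl ether undergoes a concerted suprafacial [3,3]-sigmatropic shift through a chair-like six-membered transition state, the O–CMe2 bond breaking as the terminal =CH2 carbon bonds to the free ortho carbon, and the ortho-cyclohexadienone tautomer enolises at once to the phenol, which makes each migration irreversible and, through allylic inversion, turns the 1,1-dimethylallyl ether into the linear prenyl group. The closest known reaction is the aromatic Claisen rearrangement of 1,1-dimethylallyl aryl ethers to ortho-prenylphenols, run here twice on one substrate as two independent events, so that 25 and 26 both drain into 27. No ring is closed and no stereocentre is created, and C3 is a non-acidic benzylic C–H centre outside both reacting arrays, so it keeps its (R) configuration. The step needs regioselectivity and the skeleton supplies it: O5 has C4a (fully substituted) and C6 (C–H) as ortho carbons and O2' has C1' (fully substituted) and C3' (C–H), so only attack at C6 and C3' gives a dienone that can enolise. A Cope relay from C6 to the para carbon C8 should not compete with enolisation of the C6–H dienone, while on ring B the para carbon C5' carries OMe and C6' is meta to O2' and lies outside any sigmatropic path. The weakly basic degassed amine solvent and the modest temperature allowed by the strained tertiary ethers should suppress four side reactions: ionisation with loss of isoprene, acid-catalysed closure of the new ortho-prenylphenols to 2,2-dimethylchromans, the abnormal Claisen pathway, and air oxidation of the ring-B para-methoxyphenol.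

Step 19
Reactants: 27 (3R)-5,2'-dihydroxy-7,4',5'-trimethoxy-6,3'-diprenylisoflavan
Product: 28 (3R)-5,7,2',4',5'-pentamethoxy-6,3'-diprenylisoflavan
Conditions: MeI (excess), K2CO3, DMF, rt, Ar
Reagents that add atoms: iodomethane CI
Why: Williamson methylation with a small electrophile in a dipolar aprotic solvent should reach both di-ortho-substituted phenoxides, installing the 5-OMe of the target and turning ring B into a 1,4-dimethoxyarene ready for oxidation.

Step 20
Reactants: 28 (3R)-5,7,2',4',5'-pentamethoxy-6,3'-diprenylisoflavan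
Product: 29 (3R)-5,7,4'-trimethoxy-6,3'-diprenylisoflavan-2',5'-quinone
Conditions: CAN (2.2 equiv), MeCN/H2O (3:1), −5 °C, short contact time
Reagents that add atoms: water O
Why: In this Ce(IV) oxidative demethylation the 1,2,4-trioxygenated ring B is the most easily oxidised arene and the only one with a para-dimethoxy pair (C2'/C5'), so water should add ipso at these carbons with loss of two methanol molecules, whereas the 1,3,5-trioxygenated ring A cannot form a para-quinone and prenyl side chains are known to tolerate brief treatment with this oxidant.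

Step 21
Reactants: 29 (3R)-5,7,4'-trimethoxy-6,3'-diprenylisoflavan-2',5'-quinone
Product: 30 (3R)-4'-hydroxy-5,7-dimethoxy-6,3'-diprenylisoflavan-2',5'-quinone (target)
Conditions: 0.2 M aq NaOH (2 equiv), THF, 0 °C, Ar; then cold 0.5 M HCl to pH 3
Reagents that add atoms: sodium hydroxide [Na+].[OH-]
Why: The 4'-methoxyquinone is a vinylogous ester, so hydroxide should exchange OMe by addition–elimination at C4' as in the classical alkaline hydrolysis of 2-methoxy-3-prenylquinones, and the electron-rich hydroxyquinone anion that forms resists further attack and deprotonation at C3 until the cold, dilute acidification, which is too mild to cyclise the prenyl group onto the new hydroxyl.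

## Compound list

1 | 2,4,6-trihydroxybenzaldehyde | O=Cc1c(O)cc(O)cc1O | starting material
2 | 2,6-dihydroxy-4-methoxybenzaldehyde | COc1cc(O)c(C=O)c(O)c1 | intermediate
3 | 2-formyl-5-methoxybenzene-1,3-diyl bis(4-methylbenzenesulfonate) | COc1cc(OS(=O)(=O)c2ccc(C)cc2)c(C=O)c(OS(=O)(=O)c2ccc(C)cc2)c1 | intermediate
4 | 2-(hydroxymethyl)-5-methoxybenzene-1,3-diyl bis(4-methylbenzenesulfonate) | COc1cc(OS(=O)(=O)c2ccc(C)cc2)c(CO)c(OS(=O)(=O)c2ccc(C)cc2)c1 | intermediate
5 | 2-(bromomethyl)-5-methoxybenzene-1,3-diyl bis(4-methylbenzenesulfonate) | COc1cc(OS(=O)(=O)c2ccc(C)cc2)c(CBr)c(OS(=O)(=O)c2ccc(C)cc2)c1 | intermediate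
6 | 2-hydroxy-4,5-dimethoxybenzaldehyde | COc1cc(O)c(C=O)cc1OC | starting material
7 | 2-(benzyloxy)-4,5-dimethoxybenzaldehyde | COc1cc(OCc2ccccc2)c(C=O)cc1OC | intermediate
8 | 1-(benzyloxy)-4,5-dimethoxy-2-(2-methoxyethenyl)benzene (E/Z mixture) | COC=Cc1cc(OC)c(OC)cc1OCc1ccccc1 | intermediate
9 | 2-[2-(benzyloxy)-4,5-dimethoxyphenyl]acetaldehyde | O=CCc1cc(OC)c(OC)cc1OCc1ccccc1 | intermediate
10 | 2-[2-(benzyloxy)-4,5-dimethoxyphenyl]acetic acid | OC(=O)Cc1cc(OC)c(OC)cc1OCc1ccccc1 | intermediate
11 | (R)-4-benzyl-1,3-oxazolidin-2-one | O=C1N[C@H](Cc2ccccc2)CO1 | starting material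
12 | 2-[2-(benzyloxy)-4,5-dimethoxyphenyl]acetic pivalic anhydride | CC(C)(C)C(=O)OC(=O)Cc1cc(OC)c(OC)cc1OCc1ccccc1 | intermediate
13 | (4R)-4-benzyl-3-{2-[2-(benzyloxy)-4,5-dimethoxyphenyl]acetyl}-1,3-oxazolidin-2-one | O=C(Cc1cc(OC)c(OC)cc1OCc1ccccc1)N1[C@H](Cc2ccccc2)COC1=O | intermediate
14 | sodium (Z)-enolate of 13 | [Na+].[O-]/C(=C\c1cc(OC)c(OC)cc1OCc1ccccc1)N1[C@H](Cc2ccccc2)COC1=O | intermediate
15 | (4R)-4-benzyl-3-{(2R)-2-[2-(benzyloxy)-4,5-dimethoxyphenyl]-3-[4-methoxy-2,6-bis(tosyloxy)phenyl]propanoyl}-1,3-oxazolidin-2-one | O=C([C@@H](c1cc(OC)c(OC)cc1OCc1ccccc1)Cc1c(OS(=O)(=O)c2ccc(C)cc2)cc(OC)cc1OS(=O)(=O)c1ccc(C)cc1)N1[C@H](Cc2ccccc2)COC1=O | intermediate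
16 | (2R)-2-[2-(benzyloxy)-4,5-dimethoxyphenyl]-3-[4-methoxy-2,6-bis(tosyloxy)phenyl]propan-1-ol | OC[C@@H](c1cc(OC)c(OC)cc1OCc1ccccc1)Cc1c(OS(=O)(=O)c2ccc(C)cc2)cc(OC)cc1OS(=O)(=O)c1ccc(C)cc1 | intermediate
17 | 2-{(2R)-2-[2-(benzyloxy)-4,5-dimethoxyphenyl]-3-hydroxypropyl}-5-methoxybenzene-1,3-diol | OC[C@@H](c1cc(OC)c(OC)cc1OCc1ccccc1)Cc1c(O)cc(OC)cc1O | intermediate
18 | (3R)-2'-benzyloxy-5-hydroxy-7,4',5'-trimethoxyisoflavan | COc1cc2c(c(O)c1)C[C@H](c1cc(OC)c(OC)cc1OCc1ccccc1)CO2 | intermediate
19 | (3R)-5,2'-dihydroxy-7,4',5'-trimethoxyisoflavan | COc1cc2c(c(O)c1)C[C@H](c1cc(OC)c(OC)cc1O)CO2 | intermediate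
20 | 2-methylbut-3-yn-2-ol | CC(C)(O)C#C | starting material
21 | lithium 2-methylbut-3-yn-2-olate | [Li+].[O-]C(C)(C)C#C | intermediate
22 | methyl 2-methylbut-3-yn-2-yl carbonate | COC(=O)OC(C)(C)C#C | intermediate
23 | (3R)-5,2'-bis(1,1-dimethylprop-2-ynyloxy)-7,4',5'-trimethoxyisoflavan | COc1cc2c(c(OC(C)(C)C#C)c1)C[C@H](c1cc(OC)c(OC)cc1OC(C)(C)C#C)CO2 | intermediate
24 | (3R)-5,2'-bis(1,1-dimethylallyloxy)-7,4',5'-trimethoxyisoflavan | COc1cc2c(c(OC(C)(C)C=C)c1)C[C@H](c1cc(OC)c(OC)cc1OC(C)(C)C=C)CO2 | intermediate
25 | (3R)-2'-(1,1-dimethylallyloxy)-5-hydroxy-7,4',5'-trimethoxy-6-prenylisoflavan | COc1cc2c(c(O)c1CC=C(C)C)C[C@H](c1cc(OC)c(OC)cc1OC(C)(C)C=C)CO2 | intermediate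
26 | (3R)-5-(1,1-dimethylallyloxy)-2'-hydroxy-7,4',5'-trimethoxy-3'-prenylisoflavan | COc1cc2c(c(OC(C)(C)C=C)c1)C[C@H](c1cc(OC)c(OC)c(CC=C(C)C)c1O)CO2 | intermediate
27 | (3R)-5,2'-dihydroxy-7,4',5'-trimethoxy-6,3'-diprenylisoflavan | COc1cc2c(c(O)c1CC=C(C)C)C[C@H](c1cc(OC)c(OC)c(CC=C(C)C)c1O)CO2 | intermediate
28 | (3R)-5,7,2',4',5'-pentamethoxy-6,3'-diprenylisoflavan | COc1cc2c(c(OC)c1CC=C(C)C)C[C@H](c1cc(OC)c(OC)c(CC=C(C)C)c1OC)CO2 | intermediate
29 | (3R)-5,7,4'-trimethoxy-6,3'-diprenylisoflavan-2',5'-quinone | COc1cc2c(c(OC)c1CC=C(C)C)C[C@H](C1=CC(=O)C(OC)=C(CC=C(C)C)C1=O)CO2 | intermediate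
30 | (3R)-4'-hydroxy-5,7-dimethoxy-6,3'-diprenylisoflavan-2',5'-quinone (CNP0241224.1) | COc1cc2c(c(OC)c1CC=C(C)C)C[C@H](C1=CC(=O)C(O)=C(CC=C(C)C)C1=O)CO2 | target

## Step count and risks

Total step count: 21.
Longest linear sequence: 16 steps, from 6 through steps 5 to 14 and 16 to 21.

**First risk, step 18.** The crowded tertiary ethers may ionise or fragment with loss of isoprene back to the phenols. The reaction may also stall after one migration, or a new ortho-prenylphenol may close onto its own alkene.

The fallback gives up the O-to-C transfer and installs both prenyl groups by directed metalation. It sets out from 19 and comes back at 27.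
- Diphenol 19 is treated with MOMCl and i-Pr2NEt to give the bis(methoxymethyl) ether F1.
- F1 is lithiated twice with n-BuLi/TMEDA in THF at 0 °C, at the two carbons flanked by OMOM and OMe, to give the 6,3'-dilithio species F2. C6 is preferred over C8, which lies only between OMe and the ring oxygen. C3' is preferred over C6', which has a single ortho oxygen.
- F2 is alkylated with prenyl bromide in the presence of catalytic CuBr·SMe2 to give the diprenyl bis(methoxymethyl) ether F3.
- Brief treatment of F3 with catalytic HCl in MeOH at rt removes both acetals and returns to 27.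

**Second risk, step 20.** Electron transfer may be unselective, touching ring A or the trisubstituted alkenes. Nitration at C8 or oxidative coupling at the free C6' position may also compete.

The fallback oxidises the free para-methoxyphenol instead of the dimethyl ether. This needs only a mild two-electron oxidant. It sets out from 27 and comes back at 29.
- Diphenol 27 is treated with one equivalent of PhI(OAc)2 in MeCN/H2O at 0 °C. The 2'-OH/5'-OMe pair of ring B, a hydroquinone monoether, should be oxidised first, giving the 5-hydroxy methoxyquinone F4.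
- The remaining 5-OH of F4 is methylated under neutral conditions with MeI and Ag2O in CH2Cl2 to give 29.

**Third risk, step 21.** Before the exchange is complete, base may enolise the C3–H of the methoxyquinone toward a quinone methide and erode the configuration at C3. Hydroxide may also add at the unsubstituted C6' position, with subsequent air oxidation.

The fallback removes Brønsted base and breaks a different bond: O–CH3 by SN2 at the methyl carbon, rather than C4'–O by addition–elimination. It sets out from 29 and comes back at 30.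
- Quinone 29 is treated with MgI2·OEt2 in toluene/Et2O at rt to 40 °C.
- Magnesium chelated between the C5' carbonyl oxygen and O4' activates only this methoxy group toward iodide.
- A cold, mildly acidic work-up gives 30.
- The fallback passes through no new isolable compound (entry F0).

## Further compounds

F1 | step 18 | (3R)-7,4',5'-trimethoxy-5,2'-bis(methoxymethoxy)isoflavan | COc1cc2c(c(OCOC)c1)C[C@H](c1cc(OC)c(OC)cc1OCOC)CO2
F2 | step 18 | (3R)-6,3'-dilithio-7,4',5'-trimethoxy-5,2'-bis(methoxymethoxy)isoflavan | COc1cc2c(c(OCOC)c1[Li])C[C@H](c1cc(OC)c(OC)c([Li])c1OCOC)CO2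
F3 | step 18 | (3R)-7,4',5'-trimethoxy-5,2'-bis(methoxymethoxy)-6,3'-diprenylisoflavan | COc1cc2c(c(OCOC)c1CC=C(C)C)C[C@H](c1cc(OC)c(OC)c(CC=C(C)C)c1OCOC)CO2
F4 | step 20 | (3R)-5-hydroxy-7,4'-dimethoxy-6,3'-diprenylisoflavan-2',5'-quinone | COc1cc2c(c(O)c1CC=C(C)C)C[C@H](C1=CC(=O)C(OC)=C(CC=C(C)C)C1=O)CO2
F0 | step 21 | none | none
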